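Readings and results come from a simulation on assumed constants; scatter was added.

**Two earlier runs.** Starting material, dosed into a solution held under gas phase, meets dissolved gas to give target, or turns by itself into side product. The noon run, dosed at 0.775 mM/min, ended with side product at 0.0858 of target. The midnight run, dosed faster at 1.21 mM/min, ended higher, at 0.116.

| flask | starting material | gas phase | remark | time |
|---|---|---|---|---|
| noon | 0.062 M (fed, over 80 min) | 11 mM (held) | run made earlier; the fed solution adds 0.10 times the starting volume |  |
| midnight | 0.097 M (fed, over 80 min) | 11 mM (held) | run made earlier; the fed solution adds 0.10 times the starting volume |  |
| beta | 0.044 M (fed, over 80 min) | 11 mM (held) | the fed solution adds 0.10 times the starting volume | 80 min |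
| delta | 0.044 M | 11 mM | everything together at the start, the whole solution of starting material included, so that from the start the volume is larger by 0.10 times the starting volume | 80 min |

| run | time / min | target / % | side product / % |
|---|---|---|---|
| noon | 12.0 | 9.0 | 0.8 |
| noon | 25.0 | 23.7 | 2.4 |
| noon | 40.0 | 41.0 | 4.0 |
| noon | 50.0 | 52.4 | 4.9 |
| noon | 60.0 | 63.9 | 5.7 |
| noon | 80.0 | 87.4 | 7.5 |
| midnight | 6.00 | 2.4 | 0.3 |
| midnight | 10.0 | 5.7 | 0.5 |
| midnight | 20.0 | 17.2 | 2.2 |
| midnight | 30.0 | 27.8 | 3.1 |
| midnight | 50.0 | 49.0 | 5.8 |
| midnight | 80.0 | 82.7 | 9.6 |

(standard deviation of a reading: 0.3 percentage points)

- amounts and yields of target count crystals too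
- charges are per starting volume, the dose included; the dosed solution carries all of it
- given per volume of solution although it is solid: crystals
- at the start none of the gas is dissolved
- the analysis behind the earlier runs scatters by 0.3 percentage points, standard deviation
- steps under discussion: gas phase <-> dissolved gas; starting material + dissolved gas -> target; starting material -> side product; crystals <-> target
- percentages count the whole charge, also what has not yet gone in

1. the winner by share of target in all that became target or side product; "neither" if no more than 2 percentage points parts them (beta / delta / neither)
2. share of target in all that became target or side product, beta
3. share of target in all that became target or side product, delta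

**Bench rule.** Dose slower, get cleaner. My own balance for dissolved gas says how much: transfer grows with the gap to saturation and matches uptake, which in steady dosing is about the dose. Dissolved gas then falls in line with the dose, and the ratio of side product to target goes as one over the headroom left beneath a limit. The two runs place that limit at 2.45 mM/min, the gas ceiling: the dose rate at which transfer would be fully used, a mass-transfer limit. With 0.3 percentage points on each reading, it is a loose reading. Beta doses at 0.550 mM/min, a quarter of the ceiling, so the rule gives a ratio of 0.0757 and a share of 93.0%.

**The border.** Delta has no dose rate, so the rule stops there. Its charge over the saturation concentration is 4.00, and none of the gas is dissolved at the start. Noon's side product rose at 0.0170 /min per fraction of the charge left. With half the charge present on average and target formed at the ceiling, delta's share is at most 86.8%, by my reckoning 6.2 points under beta.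

**The forecast.** It names beta, with 93.2% for beta and 82% for delta, whose charge “at once starves the gas”. Its delta lies below my upper bound.

    gas phase ⇌ dissolved gas, rate k1*(csat - [dissolved gas]) (kL = 0.00260 /s)
    starting material + dissolved gas → target (k = 0.567 /M/s)
    starting material → side product (k = 3.15 × 10⁻⁴ /s)
    crystals ⇌ target, rate k4*(cs4 - [target]) while solid is left; crystals form when [target] > cs4 (solubility = 27.0 mM, k = 0.00325 /s)

**The flask.** The winner is beta, at 93.1% against 77.4%. Delta holds side product at 22.6% after 80.0 min, with starting material at 0%. The forecast's 93.2% would be wrong for a beta charged at 0.107 M, where the share has moved by 5 points. That dose is 0.544 of the ceiling as read from the noon and midnight runs, itself a loose reading, and with that reading the headroom rule puts the share there 4.4 points below its 93.0%.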